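**Retrosynthetic overview**
1. Target 22 ← regioselective acylation of O8 in the 6,8-diol 20 with acid chloride 21 ← desilylation of 19.
2. 19 ← Ramberg–Bäcklund ring contraction of the 11-membered cyclic sulfone 16 (sulfur between C1 and C10): loss of SO2 joins C1 to C10, creates the (Z)-C1=C10 bond and turns the thiacycle into the ten-membered carbocycle.
3. 16 ← cyclic sulfide 15 ← C10 thiolate closing on the C1 chloride of chain 13 ← thia-Michael addition, syn-reduction and silylation of enone 10 ← anti, Felkin boron aldol of enone 8 with the Sharpless-derived epoxy aldehyde 4.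
4. Enabling feature: C1=C10 is the only C=C of the ring and is isolated (C2H2 and C9H2 neighbours, nearest oxygen at C8, γ to C10), so both sp2 carbons can be the α-carbons of one sulfone. The trans-4,5-epoxide and the C6–C7–C8 triad are sp3, base-stable, need a ring of at least ten atoms, and are therefore set on the open chain.
5. Ring order: oxirane (step 2) → 11-membered thiacycle (step 10) → 10-membered carbocycle (step 12).

Key step: step 12

Remark: the SMILES is read as the 1(10)Z alkene with a trans-4,5-epoxide. Germacrane numbering of the target (ring C1–C10, methyls on C4 and C10, isopropyl on C7, oxygens on C6 and C8) is used for all intermediates. C10 is carried as a mixture of epimers from 11 to 18 and is written without configuration; this has no consequence because C10 becomes sp2 in step 12.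

**Route**

Step 1
Reactants: 1 5-chloropent-1-yne
Product: 2 (E)-6-chloro-3-methylhex-2-en-1-ol
Conditions: Me3Al, Cp2ZrCl2 (cat.), CH2Cl2, 0 °C to rt; n-BuLi, THF, −78 °C; (CH2O)n, −78 °C to rt; aq. HCl
Reagents that add atoms: trimethylaluminium C[Al](C)C; formaldehyde (as paraformaldehyde) C=O
Why: Zirconium-catalysed (Negishi) carboalumination adds Me–Al syn across the alkyne with methyl on the internal carbon, and the alkenylalanate takes up formaldehyde with retention, which should give only the E trisubstituted alkene (later C4–C5) while the primary chloride stays inert.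

Step 2
Reactants: 2 (E)-6-chloro-3-methylhex-2-en-1-ol
Product: 3 [(2R,3R)-3-(3-chloropropyl)-3-methyloxiran-2-yl]methanol
Conditions: Ti(OiPr)4 (cat.), D-(−)-diethyl tartrate (cat.), t-BuOOH, 4 Å molecular sieves, CH2Cl2, −20 °C
Reagents that add atoms: tert-butyl hydroperoxide CC(C)(C)OO
Why: Sharpless asymmetric epoxidation; the D-(−)-tartrate titanium complex delivers oxygen to the face of the E allylic alcohol that gives the (2R,3R) epoxide, which is C4 and C5 of the target with C3 and C6 trans.

Step 3
Reactants: 3 [(2R,3R)-3-(3-chloropropyl)-3-methyloxiran-2-yl]methanol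
Product: 4 (2S,3R)-3-(3-chloropropyl)-3-methyloxirane-2-carbaldehyde
Conditions: TEMPO (cat.), PhI(OAc)2, CH2Cl2, rt
Reagents that add atoms: none
Why: Oxoammonium-mediated oxidation of a primary alcohol stops at the aldehyde under neutral conditions that leave the epoxide and its α-stereocentre untouched; the aldehyde is used directly.

Step 4
Reactants: 5 (E)-but-2-enal; 6 isobutylmagnesium bromide
Product: 7 (E)-6-methylhept-2-en-4-ol (racemic)
Conditions: THF, −78 °C; then 1 M HCl, 0 °C
Reagents that add atoms: none
Why: 1,2-Addition of a Grignard reagent to an enal; the racemic carbinol centre is removed in step 5.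

Step 5
Reactants: 7 (E)-6-methylhept-2-en-4-ol
Product: 8 (E)-6-methylhept-2-en-4-one
Conditions: MnO2, CH2Cl2, rt
Reagents that add atoms: none
Why: MnO2 oxidises allylic alcohols selectively to enones and leaves the E double bond unchanged.

Step 6
Reactants: 8 (E)-6-methylhept-2-en-4-one; 4 (2S,3R)-3-(3-chloropropyl)-3-methyloxirane-2-carbaldehyde
Product: 10 (1R,2S,4E)-1-[(2R,3R)-3-(3-chloropropyl)-3-methyloxiran-2-yl]-1-hydroxy-2-(propan-2-yl)hex-4-en-3-one, via dicyclohexylboron E-enolate 9 (not isolated)
Conditions: Cy2BCl, Et3N, Et2O, −78 to 0 °C; then 4, −78 to −20 °C; pH 7 buffer, MeOH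
Reagents that add atoms: none
Why: Boron-mediated aldol reaction: Cy2BCl/Et3N enolises the ketone on its only sp3 α-side (C7) to the E enolate, whose chair (Zimmerman–Traxler) transition state should give the 6,7-anti aldol, while the aldehyde is attacked anti to the epoxide C–O bond (Felkin–Anh/Cornforth), placing the C6 hydroxyl anti to the epoxide oxygen; C6 and C7 are thus both controlled by the Sharpless epoxide.

Step 7
Reactants: 10 anti-aldol β-hydroxy enone
Product: 11 S-[(5S,6R)-6-[(2R,3R)-3-(3-chloropropyl)-3-methyloxiran-2-yl]-6-hydroxy-4-oxo-5-(propan-2-yl)hexan-2-yl] ethanethioate (both C10 epimers)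
Conditions: AcSH, Et3N (cat.), CH2Cl2, 0 °C
Reagents that add atoms: thioacetic acid CC(=O)S
Why: Thia-Michael addition of thioacetic acid to the enone puts sulfur on C10; the new centre is not controlled and need not be, and the weakly basic medium should spare the epoxide and the chloride.

Step 8
Reactants: 11 β-(acetylthio) β'-hydroxy ketone
Product: 12 S-[(4R,5R,6R)-6-[(2R,3R)-3-(3-chloropropyl)-3-methyloxiran-2-yl]-4,6-dihydroxy-5-(propan-2-yl)hexan-2-yl] ethanethioate (both C10 epimers)
Conditions: Et2BOMe, THF–MeOH, −78 °C; NaBH4; AcOH, then MeOH co-evaporation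
Reagents that add atoms: none
Why: Narasaka–Prasad reduction: the C6 hydroxyl and the C8 ketone are held in a six-membered boron chelate and external hydride attacks along the axial trajectory, which should give the 6,8-syn diol (C8 set from C6); the thioester should survive at −78 °C.

Step 9
Reactants: 12 syn-diol
Product: 13 S-[(4R,5R,6R)-4,6-bis(tert-butyldimethylsilyloxy)-6-[(2R,3R)-3-(3-chloropropyl)-3-methyloxiran-2-yl]-5-(propan-2-yl)hexan-2-yl] ethanethioate (both C10 epimers)
Conditions: TBSOTf, 2,6-lutidine, CH2Cl2, −78 to 0 °C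
Reagents that add atoms: tert-butyldimethylsilyl trifluoromethanesulfonate CC(C)(C)[Si](C)(C)OS(=O)(=O)C(F)(F)F
Why: Silyl triflate with a hindered base silylates both hindered secondary alcohols; the silyl ethers keep alkoxides out of the basic steps 10 and 12, so that no epoxide migration can occur at C6.

Step 10
Reactants: 13 bis-silyl ether chloro thioacetate
Product: 15 (4R,5R,6R,7R,8R)-6,8-bis(tert-butyldimethylsilyloxy)-4,5-epoxy-7-isopropyl-4,10-dimethyl-11-membered cyclic sulfide with S between C1 and C10, via thiol 14 (not isolated)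
Conditions: K2CO3, NaI (cat.), degassed MeOH–THF, 2 mM, slow addition, 45 °C
Reagents that add atoms: none
Why: Methanolysis of the thioester frees the C10 thiolate, which should close the eleven-membered ring by SN2 at the primary C1 chloride (iodide catalysis, high dilution); thiolate alkylation is a dependable macrocyclisation, and the only other electrophile, the epoxide, is shielded by the quaternary C4 and the silyloxy-bearing C6.

Step 11
Reactants: 15 cyclic sulfide
Product: 16 the corresponding 11-membered cyclic sulfone (S-dioxide of 15)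
Conditions: mCPBA (2.5 equiv), NaHCO3, CH2Cl2, 0 °C to rt
Reagents that add atoms: 3-chloroperoxybenzoic acid OOC(=O)c1cccc(Cl)c1
Why: Peracid oxidation of sulfide to sulfone; no alkene is present at this stage, and the epoxide and the silyl ethers are inert to buffered peracid.

Step 12
Reactants: 16 cyclic sulfone
Product: 19 (1(10)Z,4R,5R,6R,7R,8R)-6,8-bis(tert-butyldimethylsilyloxy)-4,5-epoxygermacr-1(10)-ene, via α-bromo sulfone 17 (not isolated), via episulfone 18 (not isolated)
Conditions: CBr2F2, KOH/Al2O3, t-BuOH–CH2Cl2, 5 °C to rt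
Reagents that add atoms: none
Why: Ramberg–Bäcklund reaction with in situ bromination: the more accessible α-sulfonyl carbanion (C1) takes bromine from CBr2F2 to give 17, the C10 carbanion displaces bromide in a 3-exo-tet 1,3-elimination to the thiirane 1,1-dioxide 18, and 18 loses SO2 cheletropically, so that the 11-membered thiacycle contracts to the 10-membered carbocycle with the C1=C10 bond in place. The closest known reaction type is the Ramberg–Bäcklund ring contraction of medium-ring cyclic sulfones to cycloalkenes with trisubstituted double bonds. The step joins two carbons of like (nucleophilic) polarity, with the halogen transfer supplying the polarity reversal at C1. No stereocentre is created and the stereo-mixed C10 becomes sp2; the alkene geometry should follow from the cis-fused episulfone, the favoured fusion on a ten-membered ring, which gives the Z alkene (C2 and C9 cis). The step needs Z over E and carbanion chemistry confined to C1 and C10: the epoxide can be reached from C1 only in a 4-exo mode at a fully substituted carbon, the C8 oxygen is γ to C10 so β-elimination is impossible, and both hydroxyls are silylated.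

Step 13
Reactants: 19 bis-silyl ether
Product: 20 (1(10)Z,4R,5R,6R,7R,8R)-4,5-epoxygermacr-1(10)-ene-6,8-diol
Conditions: Bu4NF, AcOH, THF, rt to 40 °C
Reagents that add atoms: none
Why: Fluoride cleaves both silyl ethers; buffering with acetic acid keeps alkoxide out of the medium, so that neither Payne migration of the epoxide from C6 nor transannular attack of the alkene on the epoxide should start.

Step 14
Reactants: 20 6,8-diol; 21 3,4,5-trimethoxybenzoyl chloride
Product: 22 (1(10)Z,4R,5R,6R,7S,8R)-4,5-epoxy-6-hydroxygermacr-1(10)-en-8-yl 3,4,5-trimethoxybenzoate (target)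
Conditions: pyridine, DMAP (cat.), CH2Cl2, −40 °C
Reagents that add atoms: none
Why: Acyl transfer to the less hindered secondary alcohol: C8–OH has a CH2 neighbour, whereas C6–OH lies between the isopropyl-bearing C7 and the epoxide carbon C5 and is deactivated by the adjacent epoxide oxygen, so one equivalent of acid chloride at low temperature should acylate O8.

**Compound list**
1 | 5-chloropent-1-yne | C#CCCCCl | starting material
2 | (E)-6-chloro-3-methylhex-2-en-1-ol | OC/C=C(\C)CCCCl | intermediate
3 | [(2R,3R)-3-(3-chloropropyl)-3-methyloxiran-2-yl]methanol | ClCCC[C@@]1(C)O[C@@H]1CO | intermediate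
4 | (2S,3R)-3-(3-chloropropyl)-3-methyloxirane-2-carbaldehyde | ClCCC[C@@]1(C)O[C@@H]1C=O | intermediate
5 | (E)-but-2-enal | C/C=C/C=O | starting material
6 | isobutylmagnesium bromide | CC(C)C[Mg]Br | starting material
7 | (E)-6-methylhept-2-en-4-ol (racemic) | C/C=C/C(O)CC(C)C | intermediate
8 | (E)-6-methylhept-2-en-4-one | C/C=C/C(=O)CC(C)C | intermediate
9 | dicyclohexylboron E-enolate of 8 | C/C=C/C(=C\C(C)C)OB(C1CCCCC1)C1CCCCC1 | intermediate
10 | (1R,2S,4E)-1-[(2R,3R)-3-(3-chloropropyl)-3-methyloxiran-2-yl]-1-hydroxy-2-(propan-2-yl)hex-4-en-3-one | ClCCC[C@@]1(C)O[C@@H]1[C@H](O)[C@H](C(C)C)C(=O)/C=C/C | intermediate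
11 | S-[(5S,6R)-6-[(2R,3R)-3-(3-chloropropyl)-3-methyloxiran-2-yl]-6-hydroxy-4-oxo-5-(propan-2-yl)hexan-2-yl] ethanethioate (C10 epimers) | ClCCC[C@@]1(C)O[C@@H]1[C@H](O)[C@H](C(C)C)C(=O)CC(C)SC(C)=O | intermediate
12 | S-[(4R,5R,6R)-6-[(2R,3R)-3-(3-chloropropyl)-3-methyloxiran-2-yl]-4,6-dihydroxy-5-(propan-2-yl)hexan-2-yl] ethanethioate (C10 epimers) | ClCCC[C@@]1(C)O[C@@H]1[C@H](O)[C@H](C(C)C)[C@H](O)CC(C)SC(C)=O | intermediate
13 | S-[(4R,5R,6R)-4,6-bis(tert-butyldimethylsilyloxy)-6-[(2R,3R)-3-(3-chloropropyl)-3-methyloxiran-2-yl]-5-(propan-2-yl)hexan-2-yl] ethanethioate (C10 epimers) | ClCCC[C@@]1(C)O[C@@H]1[C@H](O[Si](C)(C)C(C)(C)C)[C@H](C(C)C)[C@H](O[Si](C)(C)C(C)(C)C)CC(C)SC(C)=O | intermediate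
14 | thiol obtained from 13 by loss of the S-acetyl group | ClCCC[C@@]1(C)O[C@@H]1[C@H](O[Si](C)(C)C(C)(C)C)[C@H](C(C)C)[C@H](O[Si](C)(C)C(C)(C)C)CC(C)S | intermediate
15 | (4R,5R,6R,7R,8R)-6,8-bis(tert-butyldimethylsilyloxy)-4,5-epoxy-7-isopropyl-4,10-dimethyl-11-membered cyclic sulfide, S between C1 and C10 (C10 epimers) | C2CC[C@@]1(C)O[C@@H]1[C@H](O[Si](C)(C)C(C)(C)C)[C@H](C(C)C)[C@H](O[Si](C)(C)C(C)(C)C)CC(C)S2 | intermediate
16 | 11-membered cyclic sulfone, S-dioxide of 15 (C10 epimers) | C2CC[C@@]1(C)O[C@@H]1[C@H](O[Si](C)(C)C(C)(C)C)[C@H](C(C)C)[C@H](O[Si](C)(C)C(C)(C)C)CC(C)S2(=O)=O | intermediate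
17 | α-bromo sulfone, 16 brominated at C1 | BrC2CC[C@@]1(C)O[C@@H]1[C@H](O[Si](C)(C)C(C)(C)C)[C@H](C(C)C)[C@H](O[Si](C)(C)C(C)(C)C)CC(C)S2(=O)=O | intermediate
18 | episulfone, thiirane 1,1-dioxide fused at C1–C10 to the ten-membered ring | C23CC[C@@]1(C)O[C@@H]1[C@H](O[Si](C)(C)C(C)(C)C)[C@H](C(C)C)[C@H](O[Si](C)(C)C(C)(C)C)CC2(C)S3(=O)=O | intermediate
19 | (1(10)Z,4R,5R,6R,7R,8R)-6,8-bis(tert-butyldimethylsilyloxy)-4,5-epoxygermacr-1(10)-ene | CC(C)(C)[Si](C)(C)O[C@@H]2C/C(C)=C\CC[C@@]3(C)O[C@@H]3[C@H](O[Si](C)(C)C(C)(C)C)[C@@H]2C(C)C | intermediate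
20 | (1(10)Z,4R,5R,6R,7R,8R)-4,5-epoxygermacr-1(10)-ene-6,8-diol | O[C@@H]2C/C(C)=C\CC[C@@]3(C)O[C@@H]3[C@H](O)[C@@H]2C(C)C | intermediate
21 | 3,4,5-trimethoxybenzoyl chloride | COc1cc(C(Cl)=O)cc(OC)c1OC | starting material
22 | (1(10)Z,4R,5R,6R,7S,8R)-4,5-epoxy-6-hydroxygermacr-1(10)-en-8-yl 3,4,5-trimethoxybenzoate | COc1cc(C(=O)O[C@@H]2C/C(C)=C\CC[C@@]3(C)O[C@@H]3[C@H](O)[C@@H]2C(C)C)cc(OC)c1OC | target

**Count**
Total steps: 14. Longest linear sequence: 12 (steps 1–3 and 6–14).

**Steps most likely to fail**

Step 12: control over the alkene geometry may be lost while the episulfone forms and collapses, and a second bromination may occur before ring closure. Fallback: thermodynamic correction in place of kinetic control. The contraction is run on 16 as above; the E isomer, (1(10)E)-6,8-bis(tert-butyldimethylsilyloxy)-4,5-epoxygermacr-1(10)-ene F1, is then equilibrated by reversible thiyl-radical addition (PhSSPh cat., 350 nm, benzene, rt). The Z isomer should be favoured because it avoids a second trans unit in a ring that already holds the trans-epoxide. The fallback sets out from 16 and comes back at 19.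

Step 10: intermolecular S-alkylation (oligomer formation) may outrun closure of the eleven-membered ring. Fallback: close a larger ring through a disulfide and then remove one sulfur. From 13, the chloride is displaced with KSAc in DMF to the bis(thioacetate) F2. Both thioesters are cleaved with N2H4·AcOH at neutral pH to the dithiol F3. F3 is oxidised at high dilution (I2, pyridine, CH2Cl2–MeOH, 1 mM) to the 12-membered cyclic disulfide F4. F4 is desulfurised with (Et2N)3P in benzene at 80 °C: the phosphine attacks the less hindered sulfur on C1, and the released C10 thiolate displaces the phosphonium sulfide at C1. The route is rejoined at 15.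

Step 14: discrimination between the C6 and C8 hydroxyls may be insufficient, giving the regioisomeric ester and the diester. Fallback: tin-directed acylation. From 20, Bu2SnO in MeOH at reflux gives the dibutylstannylene acetal F5 bridging O6 and O8. Reaction of F5 with 21 in CH2Cl2 at rt should open the acetal at the less hindered O8; aqueous work-up then gives 22.

Further compounds
F1 | step 12 | (1(10)E)-6,8-bis(tert-butyldimethylsilyloxy)-4,5-epoxygermacr-1(10)-ene | CC(C)(C)[Si](C)(C)O[C@@H]2C/C(C)=C/CC[C@@]3(C)O[C@@H]3[C@H](O[Si](C)(C)C(C)(C)C)[C@@H]2C(C)C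
F2 | step 10 | bis(thioacetate): 13 with the C1 chloride replaced by S-acetyl | CC(=O)SCCC[C@@]1(C)O[C@@H]1[C@H](O[Si](C)(C)C(C)(C)C)[C@H](C(C)C)[C@H](O[Si](C)(C)C(C)(C)C)CC(C)SC(C)=O
F3 | step 10 | C1,C10-dithiol | SCCC[C@@]1(C)O[C@@H]1[C@H](O[Si](C)(C)C(C)(C)C)[C@H](C(C)C)[C@H](O[Si](C)(C)C(C)(C)C)CC(C)S
F4 | step 10 | 12-membered cyclic disulfide, S–S between C1 and C10 | C2CC[C@@]1(C)O[C@@H]1[C@H](O[Si](C)(C)C(C)(C)C)[C@H](C(C)C)[C@H](O[Si](C)(C)C(C)(C)C)CC(C)SS2
F5 | step 14 | 6,8-O-dibutylstannylene acetal of 20 | CCCC[Sn]4(CCCC)O[C@@H]2C/C(C)=C\CC[C@@]3(C)O[C@@H]3[C@H](O4)[C@@H]2C(C)C
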